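**Retrosynthetic overview**

1. Both angelates come from angelic anhydride; the C8/C9 cis-diol comes from a C8=C9 cycloheptene (dihydroxylation anti to the C7 ester) and the C7 carbinol from a cycloheptenone (reagent-controlled reduction).
2. Key disconnection: the seven-membered ring is opened at C5–C6 by a retro-aldol to a (Z)-isopropyl enone tethered to a cyclobutanone; the aldol oxygen at C5 is removed reductively.
3. The bicyclo[3.1.1]heptanone (cyclobutane and six-membered ring) comes from an intramolecular vinylketene–alkene [2+2] cycloaddition of a dienynoic acid; its silyloxy stereocentre (the later C1 carbonyl) controls the absolute configuration.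
4. The acid is assembled by an enantioselective vinylogous Mukaiyama aldol of (2E)-3-methylpent-2-en-4-ynal with the silyl dienolate of methyl 3-methylbut-2-enoate; the remaining C4 unit is isobutyryl chloride.
5. Ring order: cyclobutane and six-membered ring together (cycloaddition), then the seven-membered ring (intramolecular aldol); the enone is unveiled late.

Assumption: the target is taken exactly as the given SMILES (both esters are angelates, (2Z)-2-methylbut-2-enoates). Tricyclic compounds are named with longipinane numbering: C1 enone carbonyl, C2=C3 enone alkene with methyl C12 on C3, C4 and C11 bridgeheads (C4 next to C3), C5 cyclobutane CH, C6 gem-dimethyl carbon, C7–C9 oxygen-bearing carbons (C7 next to C6), C10 quaternary methyl carbon.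

**Route**

Step 1
Reactants: 1 methyl 3-methylbut-2-enoate
Product: 2 (1Z)-tert-butyl[(1-methoxy-3-methylbuta-1,3-dien-1-yl)oxy]dimethylsilane
Conditions: LiN(iPr)2, THF, −78 °C; TBSCl, DMPU, −78 °C to rt
Reagents that add atoms: tert-butyldimethylsilyl chloride (TBSCl), CC(C)(C)[Si](C)(C)Cl
Why: Kinetic γ-deprotonation of the senecioate (extended enolate) and O-silylation give the silyl dienol ether needed for the vinylogous Mukaiyama aldol; no stereocentre is formed.

Step 2
Reactants: 3 (2E)-3-methylpent-2-en-4-yn-1-ol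
Product: 4 (2E)-3-methylpent-2-en-4-ynal
Conditions: MnO2 (activated, 10 equiv), CH2Cl2, rt
Reagents that add atoms: none
Why: Chemoselective MnO2 oxidation of the allylic alcohol gives the conjugated enynal with retention of the (E)-alkene; no stereocentre is formed.

Step 3
Reactants: 2 (1Z)-tert-butyl[(1-methoxy-3-methylbuta-1,3-dien-1-yl)oxy]dimethylsilane; 4 (2E)-3-methylpent-2-en-4-ynal
Product: 6 methyl (2E,5S,6E)-5-hydroxy-3,7-dimethylnona-2,6-dien-8-ynoate, via trichlorosilyl ether 5 (not isolated)
Conditions: SiCl4 (1.1 equiv), (S,S)-binaphthyldiamine-derived bisphosphoramide (Denmark catalyst, 5 mol %), iPr2NEt (10 mol %), CH2Cl2, −78 °C; aq. NaHCO3 work-up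
Reagents that add atoms: none
Why: Lewis-base-catalysed, SiCl4-mediated vinylogous Mukaiyama aldol: the dienolate attacks through its γ-carbon the aldehyde bound to the chiral phosphoramide–trichlorosilyl cation, which exposes the Si face so that C5 is formed (S) and the new enoate is (E); the handedness of the catalyst is assigned from the usual sense of induction of this system, and the antipodal catalyst would give ent-6.

Step 4
Reactants: 6 methyl (2E,5S,6E)-5-hydroxy-3,7-dimethylnona-2,6-dien-8-ynoate
Product: 7 methyl (2E,5S,6E)-5-[(tert-butyldimethylsilyl)oxy]-3,7-dimethylnona-2,6-dien-8-ynoate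
Conditions: TBSCl, imidazole, DMF, rt
Reagents that add atoms: tert-butyldimethylsilyl chloride (TBSCl), CC(C)(C)[Si](C)(C)Cl
Why: Imidazole-mediated silylation masks the hydroxyl for the acid chloride and ketene chemistry and makes it the steric control element of step 6; the stereocentre is untouched.

Step 5
Reactants: 7 methyl (2E,5S,6E)-5-[(tert-butyldimethylsilyl)oxy]-3,7-dimethylnona-2,6-dien-8-ynoate
Product: 8 (2E,5S,6E)-5-[(tert-butyldimethylsilyl)oxy]-3,7-dimethylnona-2,6-dien-8-ynoic acid
Conditions: LiOH, THF/MeOH/H2O, rt; then 1 M HCl to pH 4, 0 °C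
Reagents that add atoms: lithium hydroxide, [Li+].[OH-]
Why: Saponification (acyl–oxygen ester hydrolysis) frees the carboxylic acid without affecting the silyl ether, the alkyne or the (E)-enoate.

Step 6
Reactants: 8 (2E,5S,6E)-5-[(tert-butyldimethylsilyl)oxy]-3,7-dimethylnona-2,6-dien-8-ynoic acid
Product: 11 (1R,2S,5R,7R)-2-[(tert-butyldimethylsilyl)oxy]-7-ethynyl-7-methyl-4-methylidenebicyclo[3.1.1]heptan-6-one, via acid chloride 9 (not isolated), via vinylketene 10 (not isolated)
Conditions: (COCl)2, DMF (cat.), CH2Cl2, 0 °C; evaporate; slow addition to Et3N (3 equiv), toluene, 110 °C, 0.005 M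
Reagents that add atoms: none
Why: 1,4-Dehydrochlorination gives the vinylketene, which undergoes an intramolecular thermal ketene–alkene [2+2] cycloaddition with crossed regiochemistry (ketene carbonyl carbon to the alkene CH, ketene α-carbon to the methyl-bearing carbon); suprafacial addition to the (E)-alkene puts the ethynyl group syn to the carbonyl bridge, and allylic 1,3-strain between the alkene methyl and the silyloxy stereocentre steers the ketene to the face anti to the OTBS group, setting C1, C5 and C7 of the bicycle as (1R,5R,7R).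

Step 7
Reactants: 11 (1R,2S,5R,7R)-2-[(tert-butyldimethylsilyl)oxy]-7-ethynyl-7-methyl-4-methylidenebicyclo[3.1.1]heptan-6-one; 12 2-methylpropanoyl chloride (isobutyryl chloride)
Product: 13 2-[(tert-butyldimethylsilyl)oxy]-7-methyl-4-methylidene-7-(4-methyl-3-oxopent-1-yn-1-yl)bicyclo[3.1.1]heptan-6-one (ring stereocentres as in 11)
Conditions: PdCl2(PPh3)2 (2 mol %), CuI (4 mol %), Et3N, THF, rt
Reagents that add atoms: none
Why: Acyl Sonogashira coupling of the terminal alkyne with the acid chloride gives the ynone under conditions that leave the cyclobutanone, silyl ether and methylidene group untouched; no stereocentre is formed.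

Step 8
Reactants: 13 2-[(tert-butyldimethylsilyl)oxy]-7-methyl-4-methylidene-7-(4-methyl-3-oxopent-1-yn-1-yl)bicyclo[3.1.1]heptan-6-one
Product: 14 2-[(tert-butyldimethylsilyl)oxy]-7-methyl-4-methylidene-7-[(1Z)-4-methyl-3-oxopent-1-en-1-yl]bicyclo[3.1.1]heptan-6-one (ring stereocentres as in 11)
Conditions: H2 (1 atm), Pd on CaCO3 poisoned with Pb(OAc)2 (Lindlar catalyst), quinoline, EtOAc, 0 °C, stopped after 1 equiv H2
Reagents that add atoms: none
Why: Lindlar syn semi-hydrogenation of the ynone gives the (Z)-enone, the only geometry that lets the isopropyl ketone reach the cyclobutanone; no stereocentre is formed.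

Step 9
Reactants: 14 2-[(tert-butyldimethylsilyl)oxy]-7-methyl-4-methylidene-7-[(1Z)-4-methyl-3-oxopent-1-en-1-yl]bicyclo[3.1.1]heptan-6-one
Product: 17 1-[(tert-butyldimethylsilyl)oxy]-7-oxolongipina-3(12),8-dien-5-yl methyl oxalate, via lithium dienolate 15 (not isolated), via lithium aldolate 16 (not isolated)
Conditions: LiN(iPr)2 (1.05 equiv), THF, −78 °C, 1 h; ClCOCO2Me (2 equiv), −78 to −30 °C
Reagents that add atoms: methyl chlorooxalate (methyl 2-chloro-2-oxoacetate), COC(=O)C(Cl)=O
Why: Deprotonation can only occur at the isopropyl methine (the γ-carbon is quaternary, the cyclobutanone α-carbons are bridgeheads), and the cross-conjugated enolate closes the seven-membered ring by intramolecular aldol addition to the strained cyclobutanone, forming the C5–C6 bond and the gem-dimethyl quaternary carbon with the C5 configuration dictated by the tether; the tertiary aldolate is trapped in situ as its methyl oxalate to block retro-aldol and prepare the deoxygenation.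

Step 10
Reactants: 17 1-[(tert-butyldimethylsilyl)oxy]-7-oxolongipina-3(12),8-dien-5-yl methyl oxalate
Product: 18 1-[(tert-butyldimethylsilyl)oxy]longipina-3(12),8-dien-7-one
Conditions: Bu3SnH (2 equiv), AIBN (0.2 equiv), toluene, 100 °C
Reagents that add atoms: none
Why: Radical deoxygenation of the tertiary methyl oxalate (Barton–McCombie-type chain) replaces the C5 oxygen by hydrogen; the C5 radical belongs to three rings, so hydrogen can only enter from the exo side and C5 acquires the target configuration.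

Step 11
Reactants: 18 1-[(tert-butyldimethylsilyl)oxy]longipina-3(12),8-dien-7-one
Product: 19 (7R)-1-[(tert-butyldimethylsilyl)oxy]longipina-3(12),8-dien-7-ol
Conditions: (S)-2-methyl-CBS-oxazaborolidine (0.2 equiv), catecholborane (1.5 equiv), toluene, −78 to −40 °C; aq. NaOH work-up
Reagents that add atoms: none
Why: Corey–Bakshi–Shibata reduction: the oxazaborolidine distinguishes the quaternary C6 flank (large) from the vinyl flank (small) and delivers hydride 1,2 to one carbonyl face under reagent control, giving the (7R)-allylic alcohol, which has the C7 geometry of the target.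

Step 12
Reactants: 20 angelic acid [(2Z)-2-methylbut-2-enoic acid] (2 equiv)
Product: 21 angelic anhydride [(2Z)-2-methylbut-2-enoic anhydride]
Conditions: DCC (0.5 equiv per acid), CH2Cl2, 0 °C to rt; filter
Reagents that add atoms: none
Why: Carbodiimide dehydration of two molecules of angelic acid gives the symmetric anhydride under cold, neutral conditions that do not isomerise the (Z)-alkene to the tiglate.

Step 13
Reactants: 19 (7R)-1-[(tert-butyldimethylsilyl)oxy]longipina-3(12),8-dien-7-ol; 21 angelic anhydride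
Product: 22 1-[(tert-butyldimethylsilyl)oxy]longipina-3(12),8-dien-7-yl angelate
Conditions: LiN(SiMe3)2 (1.1 equiv), THF, −78 °C; 21 (1.5 equiv), −78 to 0 °C
Reagents that add atoms: none
Why: O-Acylation of the hindered lithium alkoxide with the anhydride at low temperature installs the C7 angelate without (Z) to (E) isomerisation and with retention at the carbinol carbon.

Step 14
Reactants: 22 1-[(tert-butyldimethylsilyl)oxy]longipina-3(12),8-dien-7-yl angelate
Product: 23 1-hydroxylongipina-3(12),8-dien-7-yl angelate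
Conditions: TBAF/AcOH (1:1, 3 equiv), THF, rt to 40 °C
Reagents that add atoms: none
Why: Fluoride desilylation buffered with acetic acid frees the C1 hydroxyl while sparing the angelate and the acid-sensitive methylidene bicycle.

Step 15
Reactants: 23 1-hydroxylongipina-3(12),8-dien-7-yl angelate
Product: 25 1-oxolongipina-2,8-dien-7-yl angelate, via deconjugated ketone 24 (not isolated)
Conditions: Dess–Martin periodinane, NaHCO3, CH2Cl2, 0 °C to rt; then DBU (0.1 equiv), 0 °C, 30 min
Reagents that add atoms: none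
Why: Dess–Martin oxidation gives the β,γ-unsaturated ketone and base-catalysed migration of the exocyclic alkene into conjugation gives the verbenone-type enone of the target; the C1 stereocentre, having served as control element, is removed.

Step 16
Reactants: 25 1-oxolongipina-2,8-dien-7-yl angelate
Product: 26 8,9-dihydroxy-1-oxolongipin-2-en-7-yl angelate
Conditions: OsO4 (5 mol %), NMO (2 equiv), acetone/H2O (8:1), rt; aq. Na2SO3
Reagents that add atoms: osmium tetroxide, O=[Os](=O)(=O)=O; N-methylmorpholine N-oxide, C[N+]1([O-])CCOCC1; water, O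
Why: Upjohn dihydroxylation is chemoselective for the only alkene that is not conjugated to a carbonyl and, following Kishi's rule, adds syn on the face anti to the allylic C7 angelate, setting the C8 and C9 hydroxyls cis to each other and trans to the C7 ester.

Step 17
Reactants: 26 8,9-dihydroxy-1-oxolongipin-2-en-7-yl angelate; 21 angelic anhydride
Product: 27 CNP0256888.1 (9-hydroxy-1-oxolongipin-2-ene-7,8-diyl diangelate)
Conditions: LiN(SiMe3)2 (1.05 equiv), THF, −78 °C; 21 (1.2 equiv), −78 to −40 °C; AcOH quench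
Reagents that add atoms: none
Why: Kinetic mono-acylation with angelic anhydride takes place at the equatorial C8 hydroxyl, which is much less hindered than the axial, neopentyl C9 hydroxyl next to quaternary C10, and gives the target without touching a stereocentre.

**Compound list**

1 | methyl 3-methylbut-2-enoate | COC(=O)C=C(C)C | starting material
2 | (1Z)-tert-butyl[(1-methoxy-3-methylbuta-1,3-dien-1-yl)oxy]dimethylsilane | C=C(C)/C=C(\O[Si](C)(C)C(C)(C)C)OC | intermediate
3 | (2E)-3-methylpent-2-en-4-yn-1-ol | C#C/C(C)=C/CO | starting material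
4 | (2E)-3-methylpent-2-en-4-ynal | C#C/C(C)=C/C=O | intermediate
5 | methyl (2E,5S,6E)-3,7-dimethyl-5-[(trichlorosilyl)oxy]nona-2,6-dien-8-ynoate (not isolated) | COC(=O)/C=C(\C)C[C@H](O[Si](Cl)(Cl)Cl)/C=C(\C)C#C | intermediate
6 | methyl (2E,5S,6E)-5-hydroxy-3,7-dimethylnona-2,6-dien-8-ynoate | COC(=O)/C=C(\C)C[C@H](O)/C=C(\C)C#C | intermediate
7 | methyl (2E,5S,6E)-5-[(tert-butyldimethylsilyl)oxy]-3,7-dimethylnona-2,6-dien-8-ynoate | COC(=O)/C=C(\C)C[C@H](O[Si](C)(C)C(C)(C)C)/C=C(\C)C#C | intermediate
8 | (2E,5S,6E)-5-[(tert-butyldimethylsilyl)oxy]-3,7-dimethylnona-2,6-dien-8-ynoic acid | OC(=O)/C=C(\C)C[C@H](O[Si](C)(C)C(C)(C)C)/C=C(\C)C#C | intermediate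
9 | (2E,5S,6E)-5-[(tert-butyldimethylsilyl)oxy]-3,7-dimethylnona-2,6-dien-8-ynoyl chloride (not isolated) | ClC(=O)/C=C(\C)C[C@H](O[Si](C)(C)C(C)(C)C)/C=C(\C)C#C | intermediate
10 | (5S,6E)-5-[(tert-butyldimethylsilyl)oxy]-7-methyl-3-methylidenenona-1,6-dien-8-yn-1-one, the vinylketene (not isolated) | O=C=CC(=C)C[C@H](O[Si](C)(C)C(C)(C)C)/C=C(\C)C#C | intermediate
11 | (1R,2S,5R,7R)-2-[(tert-butyldimethylsilyl)oxy]-7-ethynyl-7-methyl-4-methylidenebicyclo[3.1.1]heptan-6-one (ethynyl syn to the carbonyl bridge, OTBS on the carbonyl-bridge side) | O=C1[C@H]2[C@@H](O[Si](C)(C)C(C)(C)C)CC(=C)[C@@H]1[C@@]2(C)C#C | intermediate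
12 | 2-methylpropanoyl chloride (isobutyryl chloride) | CC(C)C(Cl)=O | starting material
13 | 2-[(tert-butyldimethylsilyl)oxy]-7-methyl-4-methylidene-7-(4-methyl-3-oxopent-1-yn-1-yl)bicyclo[3.1.1]heptan-6-one (ring stereocentres as in 11) | O=C1[C@H]2[C@@H](O[Si](C)(C)C(C)(C)C)CC(=C)[C@@H]1[C@@]2(C)C#CC(=O)C(C)C | intermediate
14 | 2-[(tert-butyldimethylsilyl)oxy]-7-methyl-4-methylidene-7-[(1Z)-4-methyl-3-oxopent-1-en-1-yl]bicyclo[3.1.1]heptan-6-one (ring stereocentres as in 11) | O=C1[C@H]2[C@@H](O[Si](C)(C)C(C)(C)C)CC(=C)[C@@H]1[C@@]2(C)/C=C\C(=O)C(C)C | intermediate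
15 | lithium dienolate of 14, enolised at the isopropyl carbon (not isolated) | O=C1[C@H]2[C@@H](O[Si](C)(C)C(C)(C)C)CC(=C)[C@@H]1[C@@]2(C)/C=C\C(O[Li])=C(C)C | intermediate
16 | lithium 1-[(tert-butyldimethylsilyl)oxy]-7-oxolongipina-3(12),8-dien-5-olate (not isolated) | C1=CC(=O)C(C)(C)[C@]2(O[Li])[C@H]3[C@@H](O[Si](C)(C)C(C)(C)C)CC(=C)[C@@H]2[C@]31C | intermediate
17 | 1-[(tert-butyldimethylsilyl)oxy]-7-oxolongipina-3(12),8-dien-5-yl methyl oxalate | C1=CC(=O)C(C)(C)[C@]2(OC(=O)C(=O)OC)[C@H]3[C@@H](O[Si](C)(C)C(C)(C)C)CC(=C)[C@@H]2[C@]31C | intermediate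
18 | 1-[(tert-butyldimethylsilyl)oxy]longipina-3(12),8-dien-7-one | C1=CC(=O)C(C)(C)[C@@H]2[C@H]3[C@@H](O[Si](C)(C)C(C)(C)C)CC(=C)[C@@H]2[C@]31C | intermediate
19 | (7R)-1-[(tert-butyldimethylsilyl)oxy]longipina-3(12),8-dien-7-ol | C1=C[C@@H](O)C(C)(C)[C@@H]2[C@H]3[C@@H](O[Si](C)(C)C(C)(C)C)CC(=C)[C@@H]2[C@]31C | intermediate
20 | angelic acid, (2Z)-2-methylbut-2-enoic acid | C/C=C(/C)C(=O)O | starting material
21 | angelic anhydride, (2Z)-2-methylbut-2-enoic anhydride | C/C=C(/C)C(=O)OC(=O)/C(C)=C\C | intermediate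
22 | 1-[(tert-butyldimethylsilyl)oxy]longipina-3(12),8-dien-7-yl angelate | C1=C[C@@H](OC(=O)/C(C)=C\C)C(C)(C)[C@@H]2[C@H]3[C@@H](O[Si](C)(C)C(C)(C)C)CC(=C)[C@@H]2[C@]31C | intermediate
23 | 1-hydroxylongipina-3(12),8-dien-7-yl angelate | C1=C[C@@H](OC(=O)/C(C)=C\C)C(C)(C)[C@@H]2[C@H]3[C@@H](O)CC(=C)[C@@H]2[C@]31C | intermediate
24 | 1-oxolongipina-3(12),8-dien-7-yl angelate (not isolated) | C1=C[C@@H](OC(=O)/C(C)=C\C)C(C)(C)[C@@H]2[C@H]3C(=O)CC(=C)[C@@H]2[C@]31C | intermediate
25 | 1-oxolongipina-2,8-dien-7-yl angelate | C1=C[C@@H](OC(=O)/C(C)=C\C)C(C)(C)[C@@H]2[C@H]3C(=O)C=C(C)[C@@H]2[C@]31C | intermediate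
26 | 8,9-dihydroxy-1-oxolongipin-2-en-7-yl angelate (8-OH and 9-OH cis, both trans to the 7-ester) | O[C@@H]1[C@@H](OC(=O)/C(C)=C\C)C(C)(C)[C@@H]2[C@H]3C(=O)C=C(C)[C@@H]2[C@@]3(C)[C@@H]1O | intermediate
27 | CNP0256888.1, 9-hydroxy-1-oxolongipin-2-ene-7,8-diyl diangelate | C/C=C(/C)C(=O)O[C@@H]1[C@@H](OC(=O)/C(C)=C\C)C(C)(C)[C@@H]2[C@H]3C(=O)C=C(C)[C@@H]2[C@@]3(C)[C@@H]1O | target

**Step count**

Total steps: 17. Longest linear sequence: 15 steps (3 → 4 → 6 → 7 → 8 → 11 → 13 → 14 → 17 → 18 → 19 → 22 → 23 → 25 → 26 → 27; steps 2–11 and 13–17). Steps 1 and 12 lie on side branches.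

**Steps most likely to fail, with fallbacks**

Step 6 (ketene [2+2]). The enyne alkene is a weaker nucleophile than a simple trisubstituted alkene, and the vinylketene can oligomerise. Fallback: use a keteniminium ion instead of a ketene. It sets out from 8 and comes back at 11. Acid 8 is converted through acid chloride 9 and Me2NH into the N,N-dimethylamide F1. Tf2O with 2,6-di-tert-butyl-4-methylpyridine in 1,2-dichloroethane (0 to 80 °C) generates the much more electrophilic vinylketeniminium ion, whose intramolecular [2+2] cycloaddition gives the cyclobutaniminium triflate F2. Aqueous NaHCO3 hydrolysis returns ketone 11.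

Step 9 (aldol ring closure). Enolisation of the hindered methine may be slow, the (Z)-enone may isomerise, and the congested aldolate may revert. Fallback: generate the enolate regiospecifically by conjugate reduction (reductive aldol cyclisation). It sets out from 11 and comes back at 17. Acyl Sonogashira coupling of 11 with 2-methylprop-2-enoyl chloride gives the dienynone F3, and Lindlar semi-hydrogenation gives the (Z)-divinyl ketone F4. [(Ph3P)CuH]6 (toluene, −40 °C to rt) adds hydride to the unhindered methylidene terminus, and the copper enolate formed at C6 closes onto the cyclobutanone to give the tertiary alcohol F5. ClCOCO2Me, DMAP and pyridine convert it into 17.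

Step 17 (regioselective mono-angeloylation). Competing acylation at C9, acyl migration or partial isomerisation to the tiglate would erode the yield. Fallback: differentiate the diol with protecting groups. It sets out from 26 and comes back at 27. TESCl/imidazole at −40 °C silylates only the C8 hydroxyl to give the silyl ether F6. Chloroacetic anhydride, pyridine and DMAP cap the C9 hydroxyl as the chloroacetate F7. HF·pyridine removes the triethylsilyl group to give the C8 alcohol F8. Yamaguchi esterification with angelic acid 20 (2,4,6-trichlorobenzoyl chloride, Et3N, then DMAP, toluene) gives the diangelate chloroacetate F9. Thiourea and NaHCO3 in ethanol at 50 °C remove the chloroacetate and give 27.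

**Further compounds**

F1 | step 6 | (2E,5S,6E)-5-[(tert-butyldimethylsilyl)oxy]-N,N,3,7-tetramethylnona-2,6-dien-8-ynamide | CN(C)C(=O)/C=C(\C)C[C@H](O[Si](C)(C)C(C)(C)C)/C=C(\C)C#C
F2 | step 6 | N-{2-[(tert-butyldimethylsilyl)oxy]-7-ethynyl-7-methyl-4-methylidenebicyclo[3.1.1]heptan-6-ylidene}-N-methylmethanaminium triflate (ring stereocentres as in 11) | C[N+](C)=C1[C@H]2[C@@H](O[Si](C)(C)C(C)(C)C)CC(=C)[C@@H]1[C@@]2(C)C#C.[O-]S(=O)(=O)C(F)(F)F
F3 | step 9 | 2-[(tert-butyldimethylsilyl)oxy]-7-methyl-4-methylidene-7-(4-methyl-3-oxopent-4-en-1-yn-1-yl)bicyclo[3.1.1]heptan-6-one (ring stereocentres as in 11) | O=C1[C@H]2[C@@H](O[Si](C)(C)C(C)(C)C)CC(=C)[C@@H]1[C@@]2(C)C#CC(=O)C(C)=C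
F4 | step 9 | 2-[(tert-butyldimethylsilyl)oxy]-7-methyl-4-methylidene-7-[(1Z)-4-methyl-3-oxopenta-1,4-dien-1-yl]bicyclo[3.1.1]heptan-6-one (ring stereocentres as in 11) | O=C1[C@H]2[C@@H](O[Si](C)(C)C(C)(C)C)CC(=C)[C@@H]1[C@@]2(C)/C=C\C(=O)C(C)=C
F5 | step 9 | 1-[(tert-butyldimethylsilyl)oxy]-5-hydroxylongipina-3(12),8-dien-7-one | C1=CC(=O)C(C)(C)[C@]2(O)[C@H]3[C@@H](O[Si](C)(C)C(C)(C)C)CC(=C)[C@@H]2[C@]31C
F6 | step 17 | 9-hydroxy-1-oxo-8-[(triethylsilyl)oxy]longipin-2-en-7-yl angelate | CC[Si](CC)(CC)O[C@@H]1[C@@H](OC(=O)/C(C)=C\C)C(C)(C)[C@@H]2[C@H]3C(=O)C=C(C)[C@@H]2[C@@]3(C)[C@@H]1O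
F7 | step 17 | 9-(chloroacetoxy)-1-oxo-8-[(triethylsilyl)oxy]longipin-2-en-7-yl angelate | CC[Si](CC)(CC)O[C@@H]1[C@@H](OC(=O)/C(C)=C\C)C(C)(C)[C@@H]2[C@H]3C(=O)C=C(C)[C@@H]2[C@@]3(C)[C@@H]1OC(=O)CCl
F8 | step 17 | 9-(chloroacetoxy)-8-hydroxy-1-oxolongipin-2-en-7-yl angelate | O[C@@H]1[C@@H](OC(=O)/C(C)=C\C)C(C)(C)[C@@H]2[C@H]3C(=O)C=C(C)[C@@H]2[C@@]3(C)[C@@H]1OC(=O)CCl
F9 | step 17 | 9-(chloroacetoxy)-1-oxolongipin-2-ene-7,8-diyl diangelate | C/C=C(/C)C(=O)O[C@@H]1[C@@H](OC(=O)/C(C)=C\C)C(C)(C)[C@@H]2[C@H]3C(=O)C=C(C)[C@@H]2[C@@]3(C)[C@@H]1OC(=O)CCl
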